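**Retrosynthetic overview**
1. Target 10 ⇐ 8 by one-pot hydrogenolysis (Cbz and two O-benzyl groups) with reductive N-methylation.
2. 8 ⇐ 7 by photoredox hydrodecarboxylation: the bought pipecolic stereocentre is excised after it has set the configuration at C6''.
3. 7 ⇐ lactone 6 ⇐ ester 4 by the key C6–C6'' bond formation: an anodic, aminoxyl-mediated N-acyliminium aza-Friedel–Crafts closure through the O5 ester tether, whose cis-bridge fixes both regio- and stereochemistry.
4. 4 ⇐ 2 + N-Cbz-L-pipecolic acid 3 (esterification); 2 ⇐ (S)-naringenin 1 (7,4'-di-O-benzylation).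
5. Ring order: rings A, B and C of the flavanone and the piperidine are bought intact; the only ring made is a temporary seven-membered lactone (step 3), opened again in step 4.

Assumption: commercial (2S)-naringenin and N-Cbz-L-pipecolic acid are taken as enantiopure. Flavanone atoms are numbered O1–C8a, ring B atoms carry one prime and piperidine atoms two primes.

**Step 1**
Reactants: 1 (2S)-naringenin
Product: 2 (2S)-7-benzyloxy-2-(4-benzyloxyphenyl)-5-hydroxychroman-4-one
Conditions: BnOH (2.2 equiv), PPh3, DIAD, THF, 0 °C to rt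
Reagents that add atoms: benzyl alcohol, OCc1ccccc1
Why: Mitsunobu etherification alkylates only the two acidic, unchelated phenols (7-OH, 4'-OH) and leaves the chelated 5-OH free; being base-free, it avoids the phenoxide-driven chalcone ring-opening that racemises the bought C2 centre.

**Step 2**
Reactants: 2 (2S)-7-benzyloxy-2-(4-benzyloxyphenyl)-5-hydroxychroman-4-one; 3 (2S)-1-(benzyloxycarbonyl)piperidine-2-carboxylic acid
Product: 4 (2S)-7-benzyloxy-2-(4-benzyloxyphenyl)-4-oxochroman-5-yl (2S)-1-(benzyloxycarbonyl)piperidine-2-carboxylate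
Conditions: DCC (1.5 equiv), DMAP (0.2 equiv), CH2Cl2, 0 °C to rt
Reagents that add atoms: none
Why: Steglich esterification acylates the only free hydroxyl (O5); the urethane on nitrogen blocks oxazolone formation, so C2'' stays (S), and any C2'' epimer would be a diastereomer removable by chromatography.

**Step 3**
Reactants: 4 (2S)-7-benzyloxy-2-(4-benzyloxyphenyl)-4-oxochroman-5-yl (2S)-1-(benzyloxycarbonyl)piperidine-2-carboxylate
Product: 6 bridged lactone (2S,2''S,6''R) with the new C6–C6'' bond and the C2'' carboxyl still esterified to O5, via N-acyliminium ion 5 (not isolated)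
Conditions: ketoABNO (20 mol %), Bu4NPF6, HFIP/CH2Cl2 (1:4), RVC anode, Pt cathode, undivided cell, constant potential at the aminoxyl/oxoammonium wave, 0 °C to rt, ca. 2.2 F/mol; then TfOH (10 mol %), 0 °C
Reagents that add atoms: none
Why: Proposed new method: the oxoammonium ion from ketoABNO, regenerated at the anode well below the potential at which the benzyloxyarenes or the carbamate are oxidised directly, abstracts hydride from C6''–H2, the only α-amino C–H aligned with the carbamate π-system (the axial ester holds C2''–H in the carbamate plane), and the N-acyliminium ion 5, stabilised in HFIP, is captured by C6 of ring A, the only arene carbon the O5 tether can reach (C4a is substituted, C8 is para and out of reach); a 2'',6''-bridge can only be cis, which is also the stereoelectronically preferred axial attack, so the bought (2''S) centre sets C6'' as (R), and the product is protected from over-oxidation because its remaining C6''–H is equatorial; closest known reactions are the aminoxyl-mediated Shono-type α-oxygenation of cyclic carbamates and the N-acyliminium (cation-pool) aza-Friedel–Crafts arylation.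

**Step 4**
Reactants: 6 bridged lactone (2S,2''S,6''R)
Product: 7 (2S,6R)-1-(benzyloxycarbonyl)-6-[(2S)-7-benzyloxy-2-(4-benzyloxyphenyl)-5-hydroxy-4-oxochroman-6-yl]piperidine-2-carboxylic acid
Conditions: LiOH·H2O (1.5 equiv), THF/H2O, 0 °C, 20 min; then 1 M HCl to pH 3
Reagents that add atoms: lithium hydroxide, [Li+].[OH-]
Why: Saponification of a strained aryl ester (phenoxide leaving group) is fast at 0 °C; the blocked 4'-oxygen and the 5-phenoxide formed on opening suppress flavanone ring-opening, and C6'' carries no acidic hydrogen.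

**Step 5**
Reactants: 7 (2S,6R)-1-(benzyloxycarbonyl)-6-[(2S)-7-benzyloxy-2-(4-benzyloxyphenyl)-5-hydroxy-4-oxochroman-6-yl]piperidine-2-carboxylic acid
Product: 8 benzyl (2R)-2-[(2S)-7-benzyloxy-2-(4-benzyloxyphenyl)-5-hydroxy-4-oxochroman-6-yl]piperidine-1-carboxylate
Conditions: 4CzIPN (2 mol %), 2,4,6-triisopropylbenzenethiol (20 mol %), K2HPO4 (0.5 equiv), DMF, 450 nm LEDs, rt, degassed
Reagents that add atoms: none
Why: Photoredox hydrodecarboxylation (carboxylate oxidation by excited 4CzIPN, loss of CO2, thiol hydrogen-atom transfer to the α-amino radical) removes the relay carboxyl; the radical sits only at the old C2'', so the aryl-bearing carbon, now the sole piperidine stereocentre (R), is untouched.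

**Step 6**
Reactants: 8 benzyl (2R)-2-[(2S)-7-benzyloxy-2-(4-benzyloxyphenyl)-5-hydroxy-4-oxochroman-6-yl]piperidine-1-carboxylate
Product: 10 (2S)-5,7-dihydroxy-2-(4-hydroxyphenyl)-6-[(2R)-1-methylpiperidin-2-yl]chroman-4-one, via secondary amine 9 (not isolated)
Conditions: H2 (1 atm), 10% Pd/C, aq. HCHO (1.2 equiv), MeOH/EtOAc, rt
Reagents that add atoms: formaldehyde, C=O
Why: Hydrogenolysis removes the Cbz group and both benzyl ethers, and the liberated amine undergoes reductive amination with formaldehyde on Pd; the neutral, room-temperature conditions leave the chelated ketone and both stereocentres intact.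

**Compound list**
1 | (2S)-naringenin, (2S)-5,7-dihydroxy-2-(4-hydroxyphenyl)chroman-4-one | O=C1C[C@@H](c2ccc(O)cc2)Oc2cc(O)cc(O)c21 | starting material
2 | (2S)-7-benzyloxy-2-(4-benzyloxyphenyl)-5-hydroxychroman-4-one | O=C1C[C@@H](c2ccc(OCc3ccccc3)cc2)Oc2cc(OCc3ccccc3)cc(O)c21 | intermediate
3 | (2S)-1-(benzyloxycarbonyl)piperidine-2-carboxylic acid (N-Cbz-L-pipecolic acid) | O=C(O)[C@@H]1CCCCN1C(=O)OCc1ccccc1 | starting material
4 | (2S)-7-benzyloxy-2-(4-benzyloxyphenyl)-4-oxochroman-5-yl (2S)-1-(benzyloxycarbonyl)piperidine-2-carboxylate | O=C(Oc1cc(OCc2ccccc2)cc2c1C(=O)C[C@@H](c1ccc(OCc3ccccc3)cc1)O2)[C@@H]1CCCCN1C(=O)OCc1ccccc1 | intermediate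
5 | N-acyliminium ion of 4 (C6''=N+ cation, 2''S, flavanone 2S) | O=C(Oc1cc(OCc2ccccc2)cc2c1C(=O)C[C@@H](c1ccc(OCc3ccccc3)cc1)O2)[C@@H]1CCCC=[N+]1C(=O)OCc1ccccc1 | intermediate
6 | bridged lactone: piperidine C6'' bonded to flavanone C6, C2'' carboxyl esterified to O5 (seven-membered lactone), N-Cbz, 7,4'-di-O-benzyl; 2S,2''S,6''R | O=C1Oc2c3C(=O)C[C@@H](c4ccc(OCc5ccccc5)cc4)Oc3cc(OCc3ccccc3)c2[C@H]2CCC[C@@H]1N2C(=O)OCc1ccccc1 | intermediate
7 | (2S,6R)-1-(benzyloxycarbonyl)-6-[(2S)-7-benzyloxy-2-(4-benzyloxyphenyl)-5-hydroxy-4-oxochroman-6-yl]piperidine-2-carboxylic acid | O=C(O)[C@@H]1CCC[C@H](c2c(O)c3C(=O)C[C@@H](c4ccc(OCc5ccccc5)cc4)Oc3cc2OCc2ccccc2)N1C(=O)OCc1ccccc1 | intermediate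
8 | benzyl (2R)-2-[(2S)-7-benzyloxy-2-(4-benzyloxyphenyl)-5-hydroxy-4-oxochroman-6-yl]piperidine-1-carboxylate | O=C(OCc1ccccc1)N1CCCC[C@@H]1c1c(O)c2C(=O)C[C@@H](c3ccc(OCc4ccccc4)cc3)Oc2cc1OCc1ccccc1 | intermediate
9 | (2S)-5,7-dihydroxy-2-(4-hydroxyphenyl)-6-[(2R)-piperidin-2-yl]chroman-4-one | O=C1C[C@@H](c2ccc(O)cc2)Oc2cc(O)c([C@H]3CCCCN3)c(O)c21 | intermediate
10 | (2S)-5,7-dihydroxy-2-(4-hydroxyphenyl)-6-[(2R)-1-methylpiperidin-2-yl]chroman-4-one | CN1CCCC[C@@H]1c1c(O)cc2c(c1O)C(=O)C[C@@H](c1ccc(O)cc1)O2 | target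

**Totals**
Total step count: 6. Longest linear sequence: 6 steps (1 → 2 → 4 → 6 → 7 → 8 → 10); 3 is bought and enters at step 2.

**Three steps most likely to fail**

Step 3 (the proposed new step). Risks: competing hydride abstraction at the 4'-O-benzyl CH2 or at flavanone C2–H, and slow closure of the seven-membered bridge. The fallback uses known chemistry, sets out from 3 (with 2) and comes back at 6. Acid 3 is methylated (MeI, K2CO3, DMF) to methyl (2S)-1-(benzyloxycarbonyl)piperidine-2-carboxylate F1. Direct anodic methoxylation with no arene in the cell (Shono oxidation; graphite anode, Et4NOTs, MeOH, constant current) gives methyl (2S)-1-(benzyloxycarbonyl)-6-methoxypiperidine-2-carboxylate F2. LiOH in THF/H2O gives (2S)-1-(benzyloxycarbonyl)-6-methoxypiperidine-2-carboxylic acid F3. DCC/DMAP coupling with 2 gives the tethered N,O-acetal ester F4. BF3·OEt2 (CH2Cl2, −40 to 0 °C) ionises F4 to the same N-acyliminium ion 5, which closes to 6 under the same tether control.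

Step 2. Risks: sluggish acylation of the chelated, hindered 5-OH and epimerisation of the activated acid during a long DMAP exposure. The fallback sets out from 3 and comes back at 4. Acid 3 is converted with cyanuric fluoride/pyridine (CH2Cl2, −10 °C) into the isolable, racemisation-resistant (2S)-1-(benzyloxycarbonyl)piperidine-2-carbonyl fluoride F5. F5 then acylates 2 (DMAP, iPr2NEt, CH2Cl2, rt) to give 4.

Step 6. Risks: aminomethylation of the freed ring A at C8 by formaldehyde, and over-hydrogenolysis of the benzylic C–N or C2–O1 bonds. The fallback sets out from 8 and comes back at 10. Hydrogenation over Pd/C with HCHO and 2,2'-bipyridyl (which suppresses phenolic benzyl ether cleavage) converts only the Cbz group into N-methyl, giving (2S)-7-benzyloxy-2-(4-benzyloxyphenyl)-5-hydroxy-6-[(2R)-1-methylpiperidin-2-yl]chroman-4-one F6. The benzyl ethers are then removed without hydrogen by BCl3/pentamethylbenzene (CH2Cl2, −78 °C) to give 10.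

**Further compounds**
F1 | step 3 | methyl (2S)-1-(benzyloxycarbonyl)piperidine-2-carboxylate | COC(=O)[C@@H]1CCCCN1C(=O)OCc1ccccc1
F2 | step 3 | methyl (2S)-1-(benzyloxycarbonyl)-6-methoxypiperidine-2-carboxylate (C6 epimer mixture) | COC(=O)[C@@H]1CCCC(OC)N1C(=O)OCc1ccccc1
F3 | step 3 | (2S)-1-(benzyloxycarbonyl)-6-methoxypiperidine-2-carboxylic acid (C6 epimer mixture) | O=C(O)[C@@H]1CCCC(OC)N1C(=O)OCc1ccccc1
F4 | step 3 | (2S)-7-benzyloxy-2-(4-benzyloxyphenyl)-4-oxochroman-5-yl (2S)-1-(benzyloxycarbonyl)-6-methoxypiperidine-2-carboxylate | O=C(Oc1cc(OCc2ccccc2)cc2c1C(=O)C[C@@H](c1ccc(OCc3ccccc3)cc1)O2)[C@@H]1CCCC(OC)N1C(=O)OCc1ccccc1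
F5 | step 2 | (2S)-1-(benzyloxycarbonyl)piperidine-2-carbonyl fluoride | O=C(F)[C@@H]1CCCCN1C(=O)OCc1ccccc1
F6 | step 6 | (2S)-7-benzyloxy-2-(4-benzyloxyphenyl)-5-hydroxy-6-[(2R)-1-methylpiperidin-2-yl]chroman-4-one | CN1CCCC[C@@H]1c1c(O)c2C(=O)C[C@@H](c3ccc(OCc4ccccc4)cc3)Oc2cc1OCc1ccccc1
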